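As time passes in this closed flask, pre-initiator releases initiator, and each initiator that meets free monomer begins one chain, while impurity stands on the list as a consumer of initiator.

| setting | elm | flask |
|---|---|---|
| free monomer | 0.10 M | 0.10 M |
| pre-initiator | 0.24 mol% | 0.24 mol% |
| impurity | 0.17 mM | 0.17 mM |
| remark | the very flask that is asked about, followed so far |  |
| time |  | 3.0 h |

elm run (percent of the free monomer charged)

| time / min | monomer in chains / % | free monomer / % |
|---|---|---|
| 2.00 | 0.4 | 99.0 |
| 5.00 | 3.8 | 94.5 |
| 10.0 | 12.8 | 86.7 |
| 15.0 | 18.7 | 80.4 |

(scatter of a reading: 0.5 percentage points)

- the average divides the monomer in chains by the number of chains begun, living and dead together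
- on the list of suspects stand: free monomer + initiator -> living end + monomer in chains; free monomer + living end -> monomer in chains + living end; monomer in chains + living end -> free monomer + living end; pre-initiator -> initiator; initiator + impurity -> spent initiator A; initiator + monomer in chains -> spent initiator B
- the earlier runs do not show the number of chains; that part of a forecast is a guess

- average number of monomer units in a chain (chains begun, living or dead) at 3.0 h
- part of the free monomer that has reacted at 3.0 h

This reckoning takes the number of chains from the charged pre-initiator, with the impurity as a correction to it. If each pre-initiator gives one initiator and each impurity removes one initiator, in the manner of a titration, the flask keeps the surviving chain count n, charged pre-initiator minus charged impurity, 0.0700 mM. Then dp, the monomer in chains divided by the chains begun, is the conversion c times 1430.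

The forecast gave a c of 90% and a dp of 750, saying “The number of chains is a guess”. At that conversion this reckoning gives a higher dp, 1290, so the two differ.

The flask gives a dp of 242 and a c of 22.6%.

    free monomer + initiator → living end + monomer in chains (k = 14.0 L mol⁻¹ min⁻¹)
    free monomer + living end → monomer in chains + living end, rate k2*[living end]*[free monomer] (k = 3940 L mol⁻¹ min⁻¹)
    monomer in chains + living end → free monomer + living end, rate k3*[living end] as long as [monomer in chains] is above zero (k = 305 min⁻¹)
    pre-initiator → initiator (k = 0.0824 min⁻¹)
    initiator + impurity → spent initiator A (k = 24800 L mol⁻¹ min⁻¹)
    initiator + monomer in chains → spent initiator B (k = 1.26 L mol⁻¹ min⁻¹)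

In this flask the conversion already stands at 22.6% after 0.750 h and still at 22.6% after 30.0 h. With n, the conversion reached gives a dp of 323, higher than the flask's; its living end, 9.33 × 10⁻⁵ M, exceeds n, and 15% of its impurity remains. In the neighbour flask with 0.41 mol% of pre-initiator, n becomes 0.240 mM and its 22.6% conversion gives 94.3, where that flask holds a dp of 95.7.

All runs were computed from invented constants, noise included.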